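**Retrosynthetic overview**

1. Target ⇐ C4–OH octanoylation ⇐ key C–O bond: the C16 acid opens a (3R,4R)-C3/C4 epoxide at C3, which closes the ε-lactone and sets C3 and C4.
2. Epoxide precursor ⇐ (Z)-oxonene by ring-closing metathesis at C3=C4; C7=CH2 from a C7 ketone; C16 acid from the isopropenyl group (sets C15).
3. Tetrahydrofuran ⇐ C9–O bond by oxa-Michael addition of C2–OH to a chiral ynone (C4–C9, carrying the C6 butanoate), then a deoxygenative 5-exo radical closure C10→C9.
4. C1–C2 ⇐ anti aldol of a carvone-derived α-hydroxy ketone (C11 oxygen from trans-carvone epoxide) with methacrolein.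
5. Ring order: cyclohexane (from (R)-carvone) → tetrahydrofuran → oxonene → ε-lactone.

Assumption: briarellin (eunicellane) numbering is used throughout; the target as drawn is 1S,2S,3S,4R,6R,9S,10R,11R,14R,15R, which maps onto (R)-carvone, and the starting materials 1, 5, 10 and the Shi ketone are taken as catalogue items.

**Route**

Step 1
Reactants: 1 (R)-2-hydroxypent-4-enoic acid
Product: 2 (R)-2-hydroxy-N-methoxy-N-methylpent-4-enamide
Conditions: MeNH(OMe)·HCl, EDC·HCl, HOBt (cat.), N-methylmorpholine, CH2Cl2, 0 °C to rt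
Reagents that add atoms: N,O-dimethylhydroxylamine hydrochloride, CNOC.Cl
Why: Carbodiimide amide coupling, in which the free secondary hydroxyl does not compete with the amine and the stereocentre (future C6) is untouched.

Step 2
Reactants: 2 (R)-2-hydroxy-N-methoxy-N-methylpent-4-enamide
Product: 3 (R)-1-[methoxy(methyl)amino]-1-oxopent-4-en-2-yl butanoate
Conditions: (PrCO)2O, Et3N, DMAP (cat.), CH2Cl2, 0 °C
Reagents that add atoms: butyric anhydride, CCCC(=O)OC(=O)CCC
Why: DMAP-catalysed acylation installs the C6 butanoate of the target at the outset, so no protecting group is needed.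

Step 3
Reactants: 3 (R)-1-[methoxy(methyl)amino]-1-oxopent-4-en-2-yl butanoate
Product: 4 (R)-3-oxohept-6-en-1-yn-4-yl butanoate
Conditions: HC≡CMgBr, THF, −40 to −10 °C; inverse quench into cold aq. NaHSO4
Reagents that add atoms: ethynylmagnesium bromide, C#C[Mg]Br
Why: Weinreb ketone synthesis, in which the magnesium chelate stops at the ketone and the alkynyl Grignard reagent is too unreactive to attack the butanoate at low temperature.

Step 4
Reactants: 5 (R)-(−)-carvone
Product: 6 (1R,4R,6R)-1-methyl-4-(prop-1-en-2-yl)-7-oxabicyclo[4.1.0]heptan-2-one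
Conditions: 30% H2O2, NaOH (cat.), MeOH, 0 °C
Reagents that add atoms: hydrogen peroxide, OO
Why: Weitz–Scheffer nucleophilic epoxidation, in which hydroperoxide adds to the enone β-carbon axially and anti to the isopropenyl group, so the epoxide oxygen (future C11–O) is trans to C15.

Step 5
Reactants: 6 trans-carvone epoxide
Product: 8 (1R,2S,4R)-1-methyl-4-(prop-1-en-2-yl)cyclohexane-1,2-diol, via epoxy alcohol 7 (not isolated)
Conditions: LiAlH4, THF, 0 to 40 °C
Reagents that add atoms: none
Why: Hydride reduction of the ketone followed by SN2 opening of the trisubstituted epoxide at the secondary carbon C12 leaves the tertiary C11–O bond and its configuration intact (the C10 carbinol configuration is removed in step 6).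

Step 6
Reactants: 8 (1R,2S,4R)-1-methyl-4-(prop-1-en-2-yl)cyclohexane-1,2-diol
Product: 9 (2R,5R)-2-hydroxy-2-methyl-5-(prop-1-en-2-yl)cyclohexan-1-one
Conditions: 2-iodoxybenzoic acid (IBX), EtOAc, 75 °C
Reagents that add atoms: none
Why: IBX oxidation of the secondary hydroxyl of a 1,2-diol gives the α-ketol without glycol cleavage and touches no stereocentre.

Step 7
Reactants: 9 (2R,5R)-2-hydroxy-2-methyl-5-(prop-1-en-2-yl)cyclohexan-1-one; 10 methacrolein
Product: 11 (2R,5R,6R)-2-hydroxy-6-[(1S)-1-hydroxy-2-methylprop-2-en-1-yl]-2-methyl-5-(prop-1-en-2-yl)cyclohexan-1-one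
Conditions: LiN(iPr)2 (2.2 equiv), THF, −78 °C; then 10, −78 °C; AcOH quench
Reagents that add atoms: none
Why: Kinetic lithium-enolate aldol addition, in which the ring-locked E-enolate reacts through a Zimmerman–Traxler chair (anti aldol, sets C2) and the aldehyde enters trans to the adjacent isopropenyl group (sets C1).

Step 8
Reactants: 11 aldol adduct; 4 (R)-3-oxohept-6-en-1-yn-4-yl butanoate
Product: 12 (E)-β-alkoxy enone (C2–O–C9H=C8H–C7(=O)–C6H(OCOPr)–CH2–CH=CH2 on the keto diol core)
Conditions: PMe3 (10 mol%), CH2Cl2, 0 °C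
Reagents that add atoms: none
Why: Phosphine-catalysed oxa-Michael addition of the secondary C2 hydroxyl to the ynone forms the C9–O bond as the (E)-vinylogous ester, the tertiary hydroxyl being too hindered to add.

Step 9
Reactants: 12 (E)-β-alkoxy enone
Product: 13 C10 carbinol (trans-10,11-diol) of 12
Conditions: Me4NBH(OAc)3, MeCN/AcOH, −30 °C
Reagents that add atoms: none
Why: Saksena–Evans hydroxyl-directed reduction, in which the C11 hydroxyl binds boron and delivers hydride only to the C10 ketone, so the vinylogous-ester ketone and the butanoate survive (the C10 configuration is erased in step 10).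

Step 10
Reactants: 13 C10 carbinol
Product: 15 cis-fused 2,5-cis tetrahydrofuran ketone, via benzoxazoline adduct 14 (not isolated)
Conditions: 5,7-di-tert-butyl-3-phenylbenzoxazolium tetrafluoroborate, pyridine, MTBE, rt; then [Ir(ppy)2(dtbbpy)]PF6 (2 mol%), quinuclidine (20 mol%), MTBE/N,N-dimethylacetamide, 450 nm LEDs, rt
Reagents that add atoms: none
Why: Proposed new method: the benzoxazolium salt condenses selectively with the secondary C10 hydroxyl, photo-oxidation and deprotonation of the adduct followed by β-scission give the C10 radical, and this closes 5-exo onto the tethered alkoxy enone (the tether from C1 enforces the cis ring fusion and a chair-like transition state puts the C9 side chain pseudo-equatorial, giving the 2,5-cis tetrahydrofuran) before reduction and protonation of the α-keto radical; the closest known reactions are photoredox deoxygenative couplings of benzoxazolium-activated alcohols and the tin-hydride cyclisation of β-alkoxyacrylate radicals, neither shown for a free hindered diol cyclising onto an alkoxy enone.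

Step 11
Reactants: 15 tetrahydrofuran ketone
Product: 16 (Z)-C3=C4 oxonene ketone
Conditions: second-generation Grubbs catalyst RuCl2(=CHPh)(H2IMes)(PCy3) (10 mol%), toluene (2 mM), 80 °C
Reagents that add atoms: none
Why: Ring-closing metathesis between the allyl group and the 1,1-disubstituted C3 alkene, where the cis-2,5-disubstituted tetrahydrofuran holds both chains on one face and the nine-membered ring can only hold the (Z)-alkene.

Step 12
Reactants: 16 oxonene ketone
Product: 18 (15R)-C16 primary alcohol, via catechol boronate 17 (not isolated)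
Conditions: catecholborane, RhCl(PPh3)3 (3 mol%), THF, 0 °C to rt; then H2O2, aq. NaHCO3, 0 °C
Reagents that add atoms: hydrogen peroxide, OO
Why: Rhodium-catalysed hydroboration with catecholborane is chemoselective for the 1,1-disubstituted alkene over the ketone and the trisubstituted alkene, and boron adds anti to the C1 branch in the A(1,3)-minimised rotamer of the isopropenyl group, giving 15R.

Step 13
Reactants: 18 C16 primary alcohol
Product: 19 C7 exo-methylene diol
Conditions: Zn, CH2Br2, TiCl4 (excess), THF/CH2Cl2, 0 °C to rt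
Reagents that add atoms: dibromomethane, BrCBr
Why: Takai–Lombardo methylenation is non-basic, so the α-acyloxy ketone is methylenated without epimerising C6 or opening the β-alkoxy ketone, and it tolerates esters and free hydroxyls.

Step 14
Reactants: 19 C7 exo-methylene diol
Product: 21 C16 carboxylic acid, via aldehyde 20 (not isolated)
Conditions: TEMPO (20 mol%), PhI(OAc)2, MeCN/H2O (1:1), rt
Reagents that add atoms: water, O
Why: TEMPO/PhI(OAc)2 oxidation in aqueous acetonitrile takes the primary alcohol through the aldehyde hydrate to the acid without touching the alkenes or the tertiary alcohol and without epimerising C15.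

Step 15
Reactants: 21 C16 carboxylic acid
Product: 23 hydroxy lactone, via epoxy acid 22 (not isolated)
Conditions: D-fructose-derived Shi ketone (30 mol%), KHSO5 (as Oxone, 2KHSO5·KHSO4·K2SO4), K2CO3, Bu4NHSO4, aq. Na2EDTA, MeCN/dimethoxymethane, 0 °C; then camphorsulfonic acid (10 mol%), CH2Cl2, rt
Reagents that add atoms: potassium peroxymonosulfate, [K+].OOS(=O)(=O)[O-]
Why: Shi asymmetric epoxidation (spiro transition state, same sense as for 1-substituted cycloalkenes) gives the (3R,4R)-epoxide of the electron-rich trisubstituted alkene only, and the C16 acid then opens it 7-exo at the tertiary carbon with inversion, forming the C3–O lactone bond and setting 3S and 4R.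

Step 16
Reactants: 23 hydroxy lactone
Product: 24 target
Conditions: octanoyl chloride, pyridine, DMAP (cat.), CH2Cl2, 0 °C to rt
Reagents that add atoms: octanoyl chloride, CCCCCCCC(=O)Cl
Why: DMAP-catalysed acylation of the only reactive hydroxyl (secondary C4), the tertiary C11 hydroxyl being inert.

**Compound list**

1 | (R)-2-hydroxypent-4-enoic acid | O[C@H](CC=C)C(=O)O | starting material
2 | (R)-2-hydroxy-N-methoxy-N-methylpent-4-enamide | O[C@H](CC=C)C(=O)N(C)OC | intermediate
3 | (R)-1-[methoxy(methyl)amino]-1-oxopent-4-en-2-yl butanoate | CCCC(=O)O[C@H](CC=C)C(=O)N(C)OC | intermediate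
4 | (R)-3-oxohept-6-en-1-yn-4-yl butanoate (becomes C4–C9; its stereocentre is C6) | CCCC(=O)O[C@H](CC=C)C(=O)C#C | intermediate
5 | (R)-(−)-carvone | CC1=CC[C@H](CC1=O)C(C)=C | starting material
6 | (1R,4R,6R)-1-methyl-4-(prop-1-en-2-yl)-7-oxabicyclo[4.1.0]heptan-2-one (epoxide trans to isopropenyl) | C[C@@]12O[C@@H]1C[C@H](CC2=O)C(C)=C | intermediate
7 | epoxy alcohol from 6 (C10–OH cis to the epoxide; expected major epimer) | C[C@@]12O[C@@H]1C[C@H](C[C@@H]2O)C(C)=C | intermediate (not isolated)
8 | (1R,2S,4R)-1-methyl-4-(prop-1-en-2-yl)cyclohexane-1,2-diol (tertiary OH trans to isopropenyl) | C[C@@]1(O)CC[C@H](C[C@@H]1O)C(C)=C | intermediate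
9 | (2R,5R)-2-hydroxy-2-methyl-5-(prop-1-en-2-yl)cyclohexan-1-one | C[C@@]1(O)CC[C@H](CC1=O)C(C)=C | intermediate
10 | methacrolein (2-methylprop-2-enal) | CC(=C)C=O | starting material
11 | (2R,5R,6R)-2-hydroxy-6-[(1S)-1-hydroxy-2-methylprop-2-en-1-yl]-2-methyl-5-(prop-1-en-2-yl)cyclohexan-1-one (anti aldol; C1 substituent trans to isopropenyl) | C[C@@]1(O)CC[C@@H](C(C)=C)[C@H]([C@H](O)C(C)=C)C1=O | intermediate
12 | (E)-β-alkoxy enone: C2–O of 11 joined to C9H=C8H–C7(=O)–C6H(OCOPr)–CH2CH=CH2 (6R) | C[C@@]1(O)CC[C@@H](C(C)=C)[C@H]([C@H](O/C=C/C(=O)[C@@H](CC=C)OC(=O)CCC)C(C)=C)C1=O | intermediate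
13 | C10 carbinol of 12 (C10–OH trans to C11–OH) | C[C@@]1(O)CC[C@@H](C(C)=C)[C@H]([C@H](O/C=C/C(=O)[C@@H](CC=C)OC(=O)CCC)C(C)=C)[C@H]1O | intermediate
14 | 2-alkoxy-5,7-di-tert-butyl-3-phenyl-2,3-dihydrobenzoxazole adduct of 13 at C10–O (aminal carbon unassigned) | C[C@@]1(O)CC[C@@H](C(C)=C)[C@H]([C@H](O/C=C/C(=O)[C@@H](CC=C)OC(=O)CCC)C(C)=C)[C@H]1OC2Oc3c(C(C)(C)C)cc(C(C)(C)C)cc3N2c4ccccc4 | intermediate (not isolated)
15 | cis-fused hexahydroisobenzofuran: C2 bears C3(Me)=CH2, C9 bears CH2–C7(=O)–C6H(OCOPr)–CH2CH=CH2, C11 (Me, OH), C14 isopropenyl (1S,2S,6R,9S,10R,11R,14R) | O=C(C[C@@H]1O[C@H](C(C)=C)[C@H]2[C@@H](CC[C@@](C)(O)[C@H]21)C(C)=C)[C@@H](CC=C)OC(=O)CCC | intermediate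
16 | tricyclic (Z)-C3=C4 oxonene with C7 ketone, C6 butanoate, C11–OH and C14 isopropenyl | O=C1C[C@@H]2O[C@H](/C(C)=C\C[C@H]1OC(=O)CCC)[C@H]3[C@@H](CC[C@@](C)(O)[C@H]32)C(C)=C | intermediate
17 | C16 catechol boronate of 16 (15S) | O=C1C[C@@H]2O[C@H](/C(C)=C\C[C@H]1OC(=O)CCC)[C@H]3[C@@H](CC[C@@](C)(O)[C@H]32)[C@@H](C)CB4Oc5ccccc5O4 | intermediate (not isolated)
18 | (15R)-C16 primary alcohol, C7 ketone | O=C1C[C@@H]2O[C@H](/C(C)=C\C[C@H]1OC(=O)CCC)[C@H]3[C@@H](CC[C@@](C)(O)[C@H]32)[C@@H](C)CO | intermediate
19 | C7 exo-methylene, C16 primary alcohol | C=C1C[C@@H]2O[C@H](/C(C)=C\C[C@H]1OC(=O)CCC)[C@H]3[C@@H](CC[C@@](C)(O)[C@H]32)[C@@H](C)CO | intermediate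
20 | C16 aldehyde of 19 | C=C1C[C@@H]2O[C@H](/C(C)=C\C[C@H]1OC(=O)CCC)[C@H]3[C@@H](CC[C@@](C)(O)[C@H]32)[C@@H](C)C=O | intermediate (not isolated)
21 | C16 carboxylic acid with (Z)-C3=C4 alkene | C=C1C[C@@H]2O[C@H](/C(C)=C\C[C@H]1OC(=O)CCC)[C@H]3[C@@H](CC[C@@](C)(O)[C@H]32)[C@@H](C)C(=O)O | intermediate
22 | (3R,4R)-C3/C4 epoxy acid | C=C1C[C@@H]2O[C@H]([C@]4(C)O[C@@H]4C[C@H]1OC(=O)CCC)[C@H]3[C@@H](CC[C@@](C)(O)[C@H]32)[C@@H](C)C(=O)O | intermediate (not isolated)
23 | 4-O-deoctanoyl derivative of the target (ε-lactone, free C4–OH) | C=C1C[C@@H]2O[C@H]3[C@H]4[C@@H](CC[C@@](C)(O)[C@H]42)[C@@H](C)C(=O)O[C@@]3(C)[C@H](O)C[C@H]1OC(=O)CCC | intermediate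
24 | target | C=C1C[C@@H]2O[C@H]3[C@H]4[C@@H](CC[C@@](C)(O)[C@H]42)[C@@H](C)C(=O)O[C@@]3(C)[C@H](OC(=O)CCCCCCC)C[C@H]1OC(=O)CCC | target

**Step count and risks**

Total: 16 steps (3 for ynone 4, 13 on the main line). Longest linear sequence: 13 steps from (R)-carvone (steps 4–16). No protecting group is used; every step forms a skeletal bond, sets a stereocentre, or adjusts an oxidation level to that of the target.

Steps most likely to fail:

Step 10 (the proposed new deoxygenative cyclisation). The hindered C10 hydroxyl may not condense with the benzoxazolium salt, or the radical may be reduced before it cyclises. The fallback is known chemistry and sets out from 13: PhOC(S)Cl/pyridine in CH2Cl2 at 0 °C acylates only the secondary C10 hydroxyl to give the O-phenyl thionocarbonate F1. Slow addition of Bu3SnH/AIBN in benzene at 80 °C (Barton–McCombie radical generation, then tin-hydride cyclisation onto the β-alkoxy enone) returns to the route at 15.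

Step 15 (epoxidation and lactonisation). The acid may fail to reach C3 from the face opposite the epoxide, or the epoxide may rearrange under acid. The fallback sets out from 21 and forms the lactone through the acyl C–O bond instead. Epoxidise as in step 15, then hydrolyse the epoxide with HClO4 (cat.) in THF/H2O, where water attacks the tertiary C3 with inversion, to give the (3S,4R)-dihydroxy acid F2. Octanoic anhydride/DMAP acylates the secondary C4 hydroxyl to give the seco acid F3. Shiina macrolactonisation (2-methyl-6-nitrobenzoic anhydride, DMAP, toluene, 80 °C) onto the tertiary C3 hydroxyl returns directly to 24.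

Step 7 (aldol). Anti/syn selectivity of the lithium dianion, which fixes C2 for everything downstream, may be modest. The fallback sets out from 9: TMSCl/imidazole gives the silyl ether F4. Enolisation with (c-C6H11)2BCl/Et3N in Et2O at −78 °C and addition of 10 (boron aldol, tighter Zimmerman–Traxler transition state, anti-selective) with H2O2 work-up gives the silyl-protected anti aldol F5. Citric acid in MeOH removes the silyl group and returns to the route at 11.

**Further compounds**

F1 | step 10 | O-phenyl thionocarbonate of 13 at the C10 oxygen | C[C@@]1(O)CC[C@@H](C(C)=C)[C@H]([C@H](O/C=C/C(=O)[C@@H](CC=C)OC(=O)CCC)C(C)=C)[C@H]1OC(=S)Oc2ccccc2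
F2 | step 15 | (3S,4R)-3,4-dihydroxy C16 acid (hydrolysed epoxide of 21) | C=C1C[C@@H]2O[C@H]([C@@](C)(O)[C@H](O)C[C@H]1OC(=O)CCC)[C@H]3[C@@H](CC[C@@](C)(O)[C@H]32)[C@@H](C)C(=O)O
F3 | step 15 | C4-octanoate seco acid of the target | C=C1C[C@@H]2O[C@H]([C@@](C)(O)[C@H](OC(=O)CCCCCCC)C[C@H]1OC(=O)CCC)[C@H]3[C@@H](CC[C@@](C)(O)[C@H]32)[C@@H](C)C(=O)O
F4 | step 7 | trimethylsilyl ether of 9 | C[C@@]1(O[Si](C)(C)C)CC[C@H](CC1=O)C(C)=C
F5 | step 7 | trimethylsilyl ether of 11 at the tertiary oxygen | C[C@@]1(O[Si](C)(C)C)CC[C@@H](C(C)=C)[C@H]([C@H](O)C(C)=C)C1=O
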